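The oxolane ring (O1, C2 aryl-bearing, C3, C4, C5) is disconnected at C3–C4, the lignan 8–8' bond, which joins two carbons that are both electrophilic in ionic chemistry. The key step exploits the CH2O group (C9) on C3: read as an opened oxirane, it lets Cp2TiCl turn the oxirane carbon into the C3 radical, which closes the ring 5-exo-dig onto an aryl alkyne carrying C4 and the benzylic carbon C7'. One operation gives the ring, the C3 stereocentre trans to the C2 aryl group and the free C9 alcohol. The precursor is an acyclic epoxy propargyl ether; the resulting benzylidene group is later dihydroxylated and deoxygenated at C7'.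

Key step: step 6

Remark on numbering: ring locants O1, C2, C3, C4, C5 and side-chain labels C9 (CH2O on C3) and C7' (benzylic carbon on C4) are used in all names; descriptors follow the CIP rules for each compound.
Assumption: the vinyl radical of step 6 is taken to be quenched on the side remote from C3, which gives the (E)-alkene (aryl cis to C3); the (Z)-isomer would pass through steps 7–9 in the same way and give the same final product, because C7' ends as a CH2 group.

Step 1
Reactants: 1 4-(benzyloxy)-3-methoxybenzaldehyde; 2 vinylmagnesium bromide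
Product: 3 racemic 1-[4-(benzyloxy)-3-methoxyphenyl]prop-2-en-1-ol
Conditions: CH2=CHMgBr (1.2 equiv), THF, 0 °C; then sat. aq. NH4Cl
Reagents that add atoms: none
Why: Grignard 1,2-addition of the vinyl nucleophile to the aryl aldehyde should give the allylic alcohol, whose carbinol centre is formed racemic and is resolved in step 2.

Step 2
Reactants: 3 racemic 1-[4-(benzyloxy)-3-methoxyphenyl]prop-2-en-1-ol
Product: 4 (R)-[4-(benzyloxy)-3-methoxyphenyl][(2S)-oxiran-2-yl]methanol (erythro epoxy alcohol)
Conditions: Ti(OiPr)4 (10 mol%), D-(−)-diisopropyl tartrate (15 mol%), t-BuOOH (0.45 equiv), 4 Å MS, CH2Cl2, −20 °C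
Reagents that add atoms: tert-butyl hydroperoxide, CC(C)(C)OO
Why: In this Sharpless kinetic resolution the D-tartrate catalyst should epoxidise the (S)-alcohol fast and on the face that gives the erythro epoxy alcohol, so the carbinol centre (later C2) is selected and the oxirane centre is set by the catalyst, while the slow (R)-alcohol stays behind and is removed by chromatography.

Step 3
Reactants: 5 1-(benzyloxy)-4-bromo-2-methoxybenzene; 6 prop-2-yn-1-ol
Product: 7 3-[4-(benzyloxy)-3-methoxyphenyl]prop-2-yn-1-ol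
Conditions: PdCl2(PPh3)2 (3 mol%), CuI (5 mol%), Et3N–THF, 65 °C
Reagents that add atoms: none
Why: Sonogashira coupling of the aryl bromide with the terminal alkyne should give the aryl propargyl alcohol, and no stereocentre is formed.

Step 4
Reactants: 7 3-[4-(benzyloxy)-3-methoxyphenyl]prop-2-yn-1-ol
Product: 8 1-(benzyloxy)-4-(3-bromoprop-1-yn-1-yl)-2-methoxybenzene
Conditions: CBr4, PPh3, CH2Cl2, 0 °C
Reagents that add atoms: carbon tetrabromide, BrC(Br)(Br)Br
Why: Appel bromination should convert the primary propargylic alcohol into the bromide under neutral conditions, and no stereocentre is involved.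

Step 5
Reactants: 4 (R)-[4-(benzyloxy)-3-methoxyphenyl][(2S)-oxiran-2-yl]methanol; 8 1-(benzyloxy)-4-(3-bromoprop-1-yn-1-yl)-2-methoxybenzene
Product: 9 (2S)-2-[(R)-[4-(benzyloxy)-3-methoxyphenyl]({3-[4-(benzyloxy)-3-methoxyphenyl]prop-2-yn-1-yl}oxy)methyl]oxirane
Conditions: NaH (1.2 equiv), Bu4NI (cat.), THF–DMF, −20 to 0 °C
Reagents that add atoms: none
Why: Williamson etherification of the sodium alkoxide with the reactive propargylic bromide, run cold in an aprotic medium, should outpace Payne-type epoxide migration and leaves both stereocentres untouched.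

Step 6
Reactants: 9 (2S)-2-[(R)-[4-(benzyloxy)-3-methoxyphenyl]({3-[4-(benzyloxy)-3-methoxyphenyl]prop-2-yn-1-yl}oxy)methyl]oxirane
Product: 11 [(2S,3R,4E)-2-[4-(benzyloxy)-3-methoxyphenyl]-4-{[4-(benzyloxy)-3-methoxyphenyl]methylidene}oxolan-3-yl]methanol, via titanium alkoxide 10 (not isolated)
Conditions: Cp2TiCl2 (2.5 equiv), Zn dust, THF, rt (green Cp2TiCl solution added slowly to 9); then dil. aq. HCl, 0 °C
Reagents that add atoms: none
Why: Cp2TiCl (trivalent titanium) binds the oxirane oxygen and cleaves the C3–O bond by single-electron transfer, which leaves the oxygen on C9 as a titanium alkoxide and turns the formerly electrophilic C3 into a nucleophilic secondary radical. This radical adds to the alkyne carbon C4 and closes the oxolane ring in the 5-exo-dig mode (new C3–C4 bond), and the α-aryl vinyl radical at C7' is quenched by hydrogen abstraction from THF or by a second Cp2TiCl and protonation at work-up. The closest known reaction type is the Nugent–RajanBabu titanocene-mediated reductive epoxide opening with radical cyclisation, as applied to epoxy propargyl ethers to give 3-(hydroxymethyl)-4-alkylidene oxolanes. The one new stereocentre, C3, is controlled by the existing centre C2: in the chair-like transition state the aryl group on C2 and the titanium-bound CH2O group on C3 are both pseudo-equatorial, which should give the 2,3-trans ring, and the oxirane configuration plays no part because C3 passes through a planar radical. The step needs regioselective opening to the more substituted radical, 5-exo closure in preference to 6-endo closure and cyclisation that is faster than capture of the radical by a second titanium centre (which would deoxygenate the epoxide to the allyl ether); the first is secured by radical stability, the second by the short oxygen-containing tether and the third by slow addition of the reagent together with the aryl-stabilised vinyl radical that is formed.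

Step 7
Reactants: 11 [(2S,3R,4E)-2-[4-(benzyloxy)-3-methoxyphenyl]-4-{[4-(benzyloxy)-3-methoxyphenyl]methylidene}oxolan-3-yl]methanol
Product: 12 (2S,3R,4S)-2-[4-(benzyloxy)-3-methoxyphenyl]-4-{(S)-[4-(benzyloxy)-3-methoxyphenyl](hydroxy)methyl}-3-(hydroxymethyl)oxolan-4-ol
Conditions: OsO4 (2 mol%), NMO (1.5 equiv), acetone–H2O, 0 °C to rt
Reagents that add atoms: N-methylmorpholine N-oxide, C[N+]1([O-])CCOCC1; water, O
Why: In this Upjohn dihydroxylation, allylic strain between the aryl group on C7' and C3 should place the C3 hydroxymethyl group over the β face of the alkene, so that osmium adds suprafacially to the α face and sets C4 with its hydroxyl trans to the C3 substituent, while the centre at C7' follows from syn addition to the (E)-alkene and is removed in step 9.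

Step 8
Reactants: 12 (2S,3R,4S)-2-[4-(benzyloxy)-3-methoxyphenyl]-4-{(S)-[4-(benzyloxy)-3-methoxyphenyl](hydroxy)methyl}-3-(hydroxymethyl)oxolan-4-ol
Product: 13 (S)-{(2S,3R,4S)-3-(acetoxymethyl)-2-[4-(benzyloxy)-3-methoxyphenyl]-4-hydroxyoxolan-4-yl}[4-(benzyloxy)-3-methoxyphenyl]methyl acetate
Conditions: Ac2O (2.5 equiv), pyridine, DMAP (5 mol%), CH2Cl2, 0 °C to rt
Reagents that add atoms: acetic anhydride, CC(=O)OC(C)=O
Why: Acylation under nucleophilic catalysis should esterify the primary C9 hydroxyl and the secondary benzylic C7' hydroxyl while the hindered tertiary C4 hydroxyl does not react, and no stereocentre is changed.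

Step 9
Reactants: 13 (S)-{(2S,3R,4S)-3-(acetoxymethyl)-2-[4-(benzyloxy)-3-methoxyphenyl]-4-hydroxyoxolan-4-yl}[4-(benzyloxy)-3-methoxyphenyl]methyl acetate
Product: 14 olivil monoacetate, [(2S,3R,4S)-4-hydroxy-2-(4-hydroxy-3-methoxyphenyl)-4-[(4-hydroxy-3-methoxyphenyl)methyl]oxolan-3-yl]methyl acetate
Conditions: H2 (1 atm), Pd/C (10 wt% Pd), EtOAc, rt
Reagents that add atoms: none
Why: Heterogeneous palladium-catalysed hydrogenolysis should cleave both aryl benzyl ethers and the activated benzylic C7'–OAc bond (directly or through the para-quinone methide formed once the phenol is free), which turns C7' into CH2, whereas the primary acetate, the tertiary alcohol and, with short exposure, the cyclic benzylic C2–O1 bond remain and C2, C3 and C4 are untouched.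

Compound list
1 | 4-(benzyloxy)-3-methoxybenzaldehyde | COc1cc(C=O)ccc1OCc1ccccc1 | starting material
2 | vinylmagnesium bromide | C=C[Mg]Br | starting material
3 | racemic 1-[4-(benzyloxy)-3-methoxyphenyl]prop-2-en-1-ol | COc1cc(C(O)C=C)ccc1OCc1ccccc1 | intermediate
4 | (R)-[4-(benzyloxy)-3-methoxyphenyl][(2S)-oxiran-2-yl]methanol | COc1cc([C@@H](O)[C@@H]2CO2)ccc1OCc1ccccc1 | intermediate
5 | 1-(benzyloxy)-4-bromo-2-methoxybenzene | COc1cc(Br)ccc1OCc1ccccc1 | starting material
6 | prop-2-yn-1-ol | C#CCO | starting material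
7 | 3-[4-(benzyloxy)-3-methoxyphenyl]prop-2-yn-1-ol | COc1cc(C#CCO)ccc1OCc1ccccc1 | intermediate
8 | 1-(benzyloxy)-4-(3-bromoprop-1-yn-1-yl)-2-methoxybenzene | COc1cc(C#CCBr)ccc1OCc1ccccc1 | intermediate
9 | (2S)-2-[(R)-[4-(benzyloxy)-3-methoxyphenyl]({3-[4-(benzyloxy)-3-methoxyphenyl]prop-2-yn-1-yl}oxy)methyl]oxirane | COc1cc(C#CCO[C@H](c2ccc(OCc3ccccc3)c(OC)c2)[C@@H]2CO2)ccc1OCc1ccccc1 | intermediate
10 | chlorobis(cyclopentadienyl)titanium alkoxide of 11 (tetravalent titanium bound to the C9 oxygen, written as its ions) | COc1cc(/C=C2/CO[C@H](c3ccc(OCc4ccccc4)c(OC)c3)[C@H]2C[O-])ccc1OCc1ccccc1.[Ti+4].[Cl-].C1=C[CH-]C=C1.C1=C[CH-]C=C1 | intermediate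
11 | [(2S,3R,4E)-2-[4-(benzyloxy)-3-methoxyphenyl]-4-{[4-(benzyloxy)-3-methoxyphenyl]methylidene}oxolan-3-yl]methanol | COc1cc(/C=C2/CO[C@H](c3ccc(OCc4ccccc4)c(OC)c3)[C@H]2CO)ccc1OCc1ccccc1 | intermediate
12 | (2S,3R,4S)-2-[4-(benzyloxy)-3-methoxyphenyl]-4-{(S)-[4-(benzyloxy)-3-methoxyphenyl](hydroxy)methyl}-3-(hydroxymethyl)oxolan-4-ol | COc1cc([C@H](O)[C@@]2(O)CO[C@H](c3ccc(OCc4ccccc4)c(OC)c3)[C@H]2CO)ccc1OCc1ccccc1 | intermediate
13 | (S)-{(2S,3R,4S)-3-(acetoxymethyl)-2-[4-(benzyloxy)-3-methoxyphenyl]-4-hydroxyoxolan-4-yl}[4-(benzyloxy)-3-methoxyphenyl]methyl acetate | COc1cc([C@H](OC(C)=O)[C@@]2(O)CO[C@H](c3ccc(OCc4ccccc4)c(OC)c3)[C@H]2COC(C)=O)ccc1OCc1ccccc1 | intermediate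
14 | olivil monoacetate, [(2S,3R,4S)-4-hydroxy-2-(4-hydroxy-3-methoxyphenyl)-4-[(4-hydroxy-3-methoxyphenyl)methyl]oxolan-3-yl]methyl acetate | COc1cc(C[C@@]2(O)CO[C@H](c3ccc(O)c(OC)c3)[C@H]2COC(C)=O)ccc1O | target

Total step count: 9
Longest linear sequence: 7 steps (steps 1, 2, 5, 6, 7, 8, 9 from compound 1; the branch from compound 5 through steps 3, 4, 5–9 is equally long)

Steps most likely to fail

Step 6. The C3 radical may be reduced by a second Cp2TiCl before it cyclises, after which the β-titanoxy alkyltitanium eliminates and the epoxide is deoxygenated to the allyl ether; the trans selectivity between C2 and C3 may also be low. The fallback closes the same C3–C4 bond by a two-electron organopalladium pathway, sets out from 3 and 8 and comes back to the route at 14. Racemic 3 is resolved under the conditions of step 2 with L-(+)-diisopropyl tartrate, which consumes the (R)-alcohol and leaves (S)-1-[4-(benzyloxy)-3-methoxyphenyl]prop-2-en-1-ol F1. Alkylation with 8 (NaH, THF–DMF) gives the enyne ether F2. Palladium-catalysed borylative enyne cyclisation (Pd(OAc)2 cat., B2pin2, MeOH, toluene, 50 °C) proceeds by syn hydropalladation of the alkyne and 5-exo insertion of the alkene, and should give the 2,3-trans alkylboronate F3 with a (Z)-benzylidene group. Oxidation (NaBO3·4H2O, THF–H2O) gives the (Z)-isomer of 11, alcohol F4. F4 is carried through the conditions of steps 7 and 8 via the C7'-epimeric triol F5 and diacetate F6, and the hydrogenolysis of step 9 then gives 14, because C7' ends as CH2.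

Step 9. Hydrogenolysis of the hindered benzylic acetate may be slow, so that prolonged exposure begins to cleave the benzylic C2–O1 bond and opens the ring. The fallback replaces the acetate by a strained benzylic C–O bond that is cleaved within minutes; it sets out from 11 and comes back at 14. Selective acetylation of the primary alcohol (Ac2O, pyridine, 0 °C) gives the monoacetate F9. Epoxidation with dimethyldioxirane (acetone, −20 °C, acid-free) on the α face anti to the C3 substituent gives the spiro-epoxide F10, which is used crude. Brief hydrogenolysis (H2, Pd/C, EtOAc, solid NaHCO3) cleaves the benzylic C7'–O bond of the oxirane and both benzyl ethers and gives 14.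

Step 7. Facial discrimination in the osmylation may be insufficient, which would give the C4 epimer alongside 12. The fallback raises the steric bias of the substrate with a temporary bulky group on the C9 oxygen; it sets out from 11 and comes back at 12. Silylation (t-BuPh2SiCl, imidazole, DMF) gives the silyl ether F7, whose silyl group screens the β face of the alkene. Dihydroxylation (OsO4 cat., NMO, acetone–H2O) gives the diol F8, and Bu4NF in THF removes the silyl group to give 12.

Further compounds
F1 | step 6 | (S)-1-[4-(benzyloxy)-3-methoxyphenyl]prop-2-en-1-ol | COc1cc([C@@H](O)C=C)ccc1OCc1ccccc1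
F2 | step 6 | 1-(benzyloxy)-4-[(1S)-1-({3-[4-(benzyloxy)-3-methoxyphenyl]prop-2-yn-1-yl}oxy)prop-2-en-1-yl]-2-methoxybenzene | COc1cc(C#CCO[C@H](c2ccc(OCc3ccccc3)c(OC)c2)C=C)ccc1OCc1ccccc1
F3 | step 6 | 2-{[(2S,3S,4Z)-2-[4-(benzyloxy)-3-methoxyphenyl]-4-{[4-(benzyloxy)-3-methoxyphenyl]methylidene}oxolan-3-yl]methyl}-4,4,5,5-tetramethyl-1,3,2-dioxaborolane | COc1cc(/C=C2\CO[C@H](c3ccc(OCc4ccccc4)c(OC)c3)[C@H]2CB3OC(C)(C)C(C)(C)O3)ccc1OCc1ccccc1
F4 | step 6 | [(2S,3R,4Z)-2-[4-(benzyloxy)-3-methoxyphenyl]-4-{[4-(benzyloxy)-3-methoxyphenyl]methylidene}oxolan-3-yl]methanol | COc1cc(/C=C2\CO[C@H](c3ccc(OCc4ccccc4)c(OC)c3)[C@H]2CO)ccc1OCc1ccccc1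
F5 | step 6 | (2S,3R,4S)-2-[4-(benzyloxy)-3-methoxyphenyl]-4-{(R)-[4-(benzyloxy)-3-methoxyphenyl](hydroxy)methyl}-3-(hydroxymethyl)oxolan-4-ol | COc1cc([C@@H](O)[C@@]2(O)CO[C@H](c3ccc(OCc4ccccc4)c(OC)c3)[C@H]2CO)ccc1OCc1ccccc1
F6 | step 6 | (R)-{(2S,3R,4S)-3-(acetoxymethyl)-2-[4-(benzyloxy)-3-methoxyphenyl]-4-hydroxyoxolan-4-yl}[4-(benzyloxy)-3-methoxyphenyl]methyl acetate | COc1cc([C@@H](OC(C)=O)[C@@]2(O)CO[C@H](c3ccc(OCc4ccccc4)c(OC)c3)[C@H]2COC(C)=O)ccc1OCc1ccccc1
F7 | step 7 | tert-butyl{[(2S,3R,4E)-2-[4-(benzyloxy)-3-methoxyphenyl]-4-{[4-(benzyloxy)-3-methoxyphenyl]methylidene}oxolan-3-yl]methoxy}diphenylsilane | COc1cc(/C=C2/CO[C@H](c3ccc(OCc4ccccc4)c(OC)c3)[C@H]2CO[Si](c3ccccc3)(c3ccccc3)C(C)(C)C)ccc1OCc1ccccc1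
F8 | step 7 | (2S,3R,4S)-2-[4-(benzyloxy)-3-methoxyphenyl]-4-{(S)-[4-(benzyloxy)-3-methoxyphenyl](hydroxy)methyl}-3-{[tert-butyl(diphenyl)silyl]oxymethyl}oxolan-4-ol | COc1cc([C@H](O)[C@@]2(O)CO[C@H](c3ccc(OCc4ccccc4)c(OC)c3)[C@H]2CO[Si](c3ccccc3)(c3ccccc3)C(C)(C)C)ccc1OCc1ccccc1
F9 | step 9 | [(2S,3R,4E)-2-[4-(benzyloxy)-3-methoxyphenyl]-4-{[4-(benzyloxy)-3-methoxyphenyl]methylidene}oxolan-3-yl]methyl acetate | COc1cc(/C=C2/CO[C@H](c3ccc(OCc4ccccc4)c(OC)c3)[C@H]2COC(C)=O)ccc1OCc1ccccc1
F10 | step 9 | [(2S,3S,6S,7R)-2,6-bis[4-(benzyloxy)-3-methoxyphenyl]-1,5-dioxaspiro[2.4]heptan-7-yl]methyl acetate | COc1cc([C@@H]3O[C@@]32CO[C@H](c4ccc(OCc5ccccc5)c(OC)c4)[C@H]2COC(C)=O)ccc1OCc1ccccc1
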